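**Retrosynthetic overview**
1. The target, 3-nonadecylcyclohex-2-en-1-one, has one ring: C1 carbonyl, C2=C3 with the nonadecyl chain on C3, and C4–C6 methylenes. It is opened at the C1(=O)–C6H2 bond to an acyclic C1 acyl radical, so the six-membered ring is formed last and in one operation.
2. Enabling feature: C1 is conjugated with C2=C3, so the acyl radical is equally a C1=C2 ketene with its spin on C3, and C3 carries both the chain and the C4–C5–C6 unit. Stored as a cyclopropane on C3, that unit opens to place the radical on C6, and closure of C6 on the ketene carbon C1 gives the cyclohexenone while the three-membered ring disappears.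
3. The radical precursor is an acyclic Se-phenyl 3-cyclopropyl-2-enoate selenoester, made from the corresponding acid and ethyl ester.
4. The ester comes from copper-mediated conjugate addition of the nonadecyl Grignard reagent (from 1-bromononadecane) to ethyl 3-cyclopropylprop-2-ynoate; the cyclopropane is bought.

Key step: step 4

Assumption: ethyl 3-cyclopropylprop-2-ynoate is taken as a catalogue compound (otherwise one step from ethynylcyclopropane, n-BuLi and ethyl chloroformate). The C2=C3 geometry of the acyclic intermediates is treated as inconsequential because the radical of step 4 loses it.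

Step 1
Reactants: 1 1-bromononadecane; 2 ethyl 3-cyclopropylprop-2-ynoate
Product: 5 ethyl (2Z)-3-cyclopropyldocos-2-enoate, via nonadecylmagnesium bromide 3 (not isolated), via nonadecylcopper 4 (not isolated)
Conditions: Mg, I2 (cat.), THF, 50 °C; CuBr·SMe2 (1 equiv per RMgBr), −40 °C; then 2, −78 °C; 1 M HCl
Reagents that add atoms: magnesium, [Mg]; copper monobromide dimethyl sulfide complex, CSC.[Cu]Br
Why: The stoichiometric organocopper reagent 4, made by transmetalation of the Grignard reagent 3, should add across the ynoate triple bond by syn carbocupration (copper-mediated conjugate addition), and cold protonation of the configurationally stable alkenylcopper should give the (2Z) enoate, magnesium and copper leaving as salts on work-up while ester and cyclopropane stay inert to RCu at −78 °C.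

Step 2
Reactants: 5 ethyl (2Z)-3-cyclopropyldocos-2-enoate
Product: 6 (2Z)-3-cyclopropyldocos-2-enoic acid
Conditions: LiOH·H2O (5 equiv), THF/MeOH/H2O, 60 °C; then 1 M HCl
Reagents that add atoms: lithium hydroxide, [Li+].[OH-]
Why: Saponification (ester hydrolysis by acyl–oxygen cleavage) should free the acid, since the trisubstituted alkene and the unactivated cyclopropane are inert to hydroxide and any E/Z drift is without consequence.

Step 3
Reactants: 6 (2Z)-3-cyclopropyldocos-2-enoic acid
Product: 7 Se-phenyl (2Z)-3-cyclopropyldocos-2-eneselenoate
Conditions: (PhSe)2 (1.3 equiv), PBu3 (1.5 equiv), CH2Cl2, 0 °C to rt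
Reagents that add atoms: diphenyl diselenide, c1ccccc1[Se][Se]c1ccccc1
Why: Phosphine-mediated redox condensation of a carboxylic acid with a diselenide (acyloxyphosphonium salt captured by benzeneselenolate) is a standard neutral route to Se-phenyl selenoesters and should leave alkene and cyclopropane untouched.

Step 4
Reactants: 7 Se-phenyl (2Z)-3-cyclopropyldocos-2-eneselenoate
Product: 9 3-nonadecylcyclohex-2-en-1-one, via 3-nonadecylcyclohex-3-en-1-one 8 (not isolated)
Conditions: Bu3SnH (1.3 equiv), AIBN (0.2 equiv), syringe pump, PhH (5 mM), 80 °C; then DBU (0.3 equiv), rt
Reagents that add atoms: none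
Why: Bu3Sn• should abstract the phenylselanyl group of 7 to give the C1 acyl radical, which is conjugated with C2=C3 and therefore reacts as its α-ketenyl form (C2=C1=O ketene, spin on C3); C3 is then a cyclopropylcarbinyl radical and opens to the homoallylic primary radical on C6 with a new C3=C4 bond. That C6 radical adds to the ketene carbon C1 in a six-membered closure (endo for the C1=C2 bond, which ends inside the ring, and exo for C=O), forming the C1–C6 bond and a ring radical delocalised over C2–C3–C4 next to the C1 carbonyl, which takes hydrogen from Bu3SnH at C4 to give 9 directly or at C2 to give 8; DBU then moves C3=C4 of 8 into conjugation, so both converge on 9. The closest known reaction type is the tin hydride cascade of α,β-unsaturated acyl radicals from Se-phenyl selenoesters, whose α-ketenyl alkyl radical forms cyclise, open adjacent cyclopropanes and are recaptured at the ketene carbon to give cycloalkenones. No stereocentre is created. The step needs (a) the cascade to outrun hydrogen transfer to the acyl and C6 radicals, which high dilution, slow stannane addition and the fast opening of a cyclopropylcarbinyl radical should secure, and (b) C2 and C5 cis on the new C3=C4 bond, which the substrate cannot fix but should reach by reversible opening and reclosure of the cyclopropane, only the cis radical being drained by ring closure; for the same reason the C2=C3 geometry of 7 does not matter.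

**Compound list**
1 | 1-bromononadecane | CCCCCCCCCCCCCCCCCCCBr | starting material
2 | ethyl 3-cyclopropylprop-2-ynoate | CCOC(=O)C#CC1CC1 | starting material
3 | nonadecylmagnesium bromide | CCCCCCCCCCCCCCCCCCC[Mg]Br | intermediate (not isolated)
4 | nonadecylcopper | CCCCCCCCCCCCCCCCCCC[Cu] | intermediate (not isolated)
5 | ethyl (2Z)-3-cyclopropyldocos-2-enoate | CCOC(=O)/C=C(/CCCCCCCCCCCCCCCCCCC)C1CC1 | intermediate
6 | (2Z)-3-cyclopropyldocos-2-enoic acid | OC(=O)/C=C(/CCCCCCCCCCCCCCCCCCC)C1CC1 | intermediate
7 | Se-phenyl (2Z)-3-cyclopropyldocos-2-eneselenoate | O=C(/C=C(/CCCCCCCCCCCCCCCCCCC)C1CC1)[Se]c1ccccc1 | intermediate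
8 | 3-nonadecylcyclohex-3-en-1-one | CCCCCCCCCCCCCCCCCCCC1=CCCC(=O)C1 | intermediate (not isolated)
9 | 3-nonadecylcyclohex-2-en-1-one | CCCCCCCCCCCCCCCCCCCC1=CC(=O)CCC1 | target

**Step count and risks**
Total steps: 4. Longest linear sequence: 4 steps (from 1 and 2 to 9).

Steps most likely to fail:

Step 4 (key step). What may go wrong: hydrogen transfer to the acyl radical or to the ring-opened C6 radical before ring closure, or unfavourable partitioning of the opened radical between its two C3=C4 geometries, so that acyclic reduction products or ketene oligomers dominate. Fallback (metal-catalysed [5+1] carbonylation of a vinylcyclopropane in place of the radical cascade): it sets out from the Grignard reagent 3, made from 1 as in step 1. Acylation of 3 with N-methoxy-N-methylcyclopropanecarboxamide (THF, 0 °C; 1 M HCl) should give 1-cyclopropylicosan-1-one F1. Wittig methylenation (Ph3PCH3Br, KOtBu, THF, 0 °C to rt) should give 2-cyclopropylhenicos-1-ene F2. Carbonylation under a cationic monovalent rhodium catalyst ([Rh(CO)2Cl]2 5 mol %, dppp 10 mol %, AgOTf 12 mol %, CO 0.2 atm in N2, DCE, 85 °C) should open the cyclopropane to a σ-alkyl/π-allyl rhodacycle, insert CO and reductively eliminate to the β,γ-enone. The fallback thus comes back to the route at 8, which DBU converts into 9 as in step 4.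

Step 1. What may go wrong: 1,2-addition of the organometallic to the ester, Wurtz coupling during formation of the long-chain Grignard reagent, or decomposition and poor solubility of the organocopper at low temperature. Fallback (cross-coupling on an enol triflate in place of conjugate addition): commercially available ethyl 3-cyclopropyl-3-oxopropanoate is converted (Tf2O, aq Me4NOH, toluene, 0 °C) into ethyl (2E)-3-cyclopropyl-3-[(trifluoromethanesulfonyl)oxy]prop-2-enoate F3. Iron-catalysed cross-coupling of F3 with the Grignard reagent 3 (Fe(acac)3 5 mol %, THF/NMP, −30 °C) should replace the triflate by the nonadecyl group with retention of geometry. The fallback sets out from 3 and comes back to the route at 5.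

Step 3. What may go wrong: conjugate addition of the phosphine or of benzeneselenolate to the enoic acid, or sluggish activation of the hindered β,β-disubstituted acid. Fallback (acylation of the selenol by an acid chloride in place of redox condensation): it sets out from 6, which with (COCl)2 and DMF (cat.) in CH2Cl2 should give (2Z)-3-cyclopropyldocos-2-enoyl chloride F4. Treatment of F4 with PhSeH and pyridine (CH2Cl2, 0 °C) should give the selenoester, so the fallback comes back to the route at 7.

**Further compounds**
F1 | step 4 | 1-cyclopropylicosan-1-one | CCCCCCCCCCCCCCCCCCCC(=O)C1CC1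
F2 | step 4 | 2-cyclopropylhenicos-1-ene | C=C(CCCCCCCCCCCCCCCCCCC)C1CC1
F3 | step 1 | ethyl (2E)-3-cyclopropyl-3-[(trifluoromethanesulfonyl)oxy]prop-2-enoate | CCOC(=O)/C=C(/OS(=O)(=O)C(F)(F)F)C1CC1
F4 | step 3 | (2Z)-3-cyclopropyldocos-2-enoyl chloride | ClC(=O)/C=C(/CCCCCCCCCCCCCCCCCCC)C1CC1
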